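**Retrosynthetic overview**
- Target 19 ⇐ TBDPS ether 18 ⇐ cis-epoxy alcohol dimethyl ketal 17 (ketal hydrolysis unmasks the enone carbonyl last).
- 17 ⇐ hydroxyl-directed epoxidation of (S)-dienol 16 ⇐ CBS reduction of the cross-conjugated dienone (quinone monoketal) 15.
- 15 ⇐ phenol 12 by PhI(OAc)2/MeOH dearomatisation, then TBS→Ac exchange.
- 12 ⇐ key intermolecular Michael addition of the lithiated ω-silyloxy-farnesyl phenyl sulfone 5 to quinone monoketal 9 (ring C–C1′ bond), loss of MeOH, Pd/hydride desulfonylation.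
- Rings: the carbocycle is the benzene ring of 2-hydroxy-5-methoxybenzaldehyde (dearomatised in step 7, rearomatised in step 8, dearomatised for good in step 10); the oxirane is the only ring formed, in step 14.

Assumption: commercial (2E,6E)-farnesol is used and its geometry is carried through; "TBDPSO-farnesyl" below means (2E,6E,10E)-12-(tert-butyldiphenylsilyloxy)-3,7,11-trimethyldodeca-2,6,10-trien-1-yl, and TBS = tert-butyldimethylsilyl.

Step 1
Reactants: 1 (2E,6E)-farnesol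
Product: 2 (2E,6E)-farnesyl bromide
Conditions: PBr3 (0.4 equiv), Et2O, –10 → 0 °C; used crude
Reagents that add atoms: phosphorus tribromide BrP(Br)Br
Why: Appel-free SN2 bromination of a primary allylic alcohol with PBr3 proceeds cold without allylic transposition or E/Z loss.

Step 2
Reactants: 2 (2E,6E)-farnesyl bromide
Product: 3 (2E,6E)-farnesyl phenyl sulfone
Conditions: PhSO2Na, DMF, rt
Reagents that add atoms: sodium benzenesulfinate [Na+].[O-]S(=O)c1ccccc1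
Why: S-alkylation (SN2) of the sulfinate at the primary allylic carbon gives the sulfone that later serves as the Michael donor.

Step 3
Reactants: 3 (2E,6E)-farnesyl phenyl sulfone
Product: 4 (2E,6E,10E)-2,6,10-trimethyl-12-(phenylsulfonyl)dodeca-2,6,10-trien-1-ol
Conditions: SeO2 (0.3 equiv), t-BuOOH (3 equiv), salicylic acid (0.1 equiv), CH2Cl2, 0 °C → rt; stop at partial conversion, recycle 3
Reagents that add atoms: tert-butyl hydroperoxide CC(C)(C)OO
Why: Sharpless-type catalytic SeO2 allylic oxidation (ene reaction/[2,3] shift) attacks the most electron-rich terminal trisubstituted alkene and gives the (E)-allylic alcohol, the sulfone-deactivated 2,3-alkene being spared.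

Step 4
Reactants: 4 (2E,6E,10E)-2,6,10-trimethyl-12-(phenylsulfonyl)dodeca-2,6,10-trien-1-ol
Product: 5 tert-butyl(diphenyl){[(2E,6E,10E)-2,6,10-trimethyl-12-(phenylsulfonyl)dodeca-2,6,10-trien-1-yl]oxy}silane
Conditions: TBDPSCl, imidazole, DMF, rt
Reagents that add atoms: tert-butyl(chloro)diphenylsilane CC(C)(C)[Si](Cl)(c1ccccc1)c1ccccc1
Why: Standard silylation gives an ether that survives BuLi, hydride, mild acid and oxidants and is orthogonal to the ring TBS ether.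

Step 5
Reactants: 6 2-hydroxy-5-methoxybenzaldehyde
Product: 7 2-(hydroxymethyl)-4-methoxyphenol
Conditions: NaBH4, MeOH, 0 °C
Reagents that add atoms: none
Why: Borohydride reduction of the aryl aldehyde gives the benzylic alcohol that becomes the CH2OAc carbon.

Step 6
Reactants: 7 2-(hydroxymethyl)-4-methoxyphenol
Product: 8 2-{[(tert-butyldimethylsilyl)oxy]methyl}-4-methoxyphenol
Conditions: TBSCl (1.05 equiv), imidazole, CH2Cl2, 0 °C (any aryl silyl ether is cleaved back with K2CO3/MeOH)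
Reagents that add atoms: tert-butyl(chloro)dimethylsilane CC(C)(C)[Si](C)(C)Cl
Why: Selective O-silylation of the primary alcohol, which reacts faster than the hydrogen-bonded ortho-substituted phenol.

Step 7
Reactants: 8 2-{[(tert-butyldimethylsilyl)oxy]methyl}-4-methoxyphenol
Product: 9 2-{[(tert-butyldimethylsilyl)oxy]methyl}-4,4-dimethoxycyclohexa-2,5-dien-1-one
Conditions: PhI(OAc)2 (1.1 equiv), NaHCO3, MeOH, 0 °C
Reagents that add atoms: methanol CO
Why: Hypervalent-iodine oxidative dearomatisation of a p-methoxyphenol traps methanol at the para carbon and gives the quinone monoketal (Michael acceptor).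

Step 8
Reactants: 5 tert-butyl(diphenyl){[(2E,6E,10E)-2,6,10-trimethyl-12-(phenylsulfonyl)dodeca-2,6,10-trien-1-yl]oxy}silane; 9 2-{[(tert-butyldimethylsilyl)oxy]methyl}-4,4-dimethoxycyclohexa-2,5-dien-1-one
Product: 11 2-{[(tert-butyldimethylsilyl)oxy]methyl}-4-methoxy-5-[(2E,6E,10E)-12-(tert-butyldiphenylsilyloxy)-3,7,11-trimethyl-1-(phenylsulfonyl)dodeca-2,6,10-trien-1-yl]phenol, via Michael-adduct cyclohexenone 10 (not isolated)
Conditions: 5, n-BuLi (1.05 equiv), THF/DMPU, –78 °C; add 9, –78 → –40 °C; AcOH quench at –78 °C; then CSA (10 mol %), 4 Å MS, CH2Cl2, rt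
Reagents that add atoms: none
Why: Intermolecular Michael addition of the soft α-sulfonyl allyl anion (through its α-carbon, the γ-carbon being fully substituted) to the β-carbon of the unsubstituted enone arm of the dienone, followed by acid-promoted loss of MeOH to rearomatise; the new sulfonyl-bearing stereocentre is inconsequential because it is removed in step 9.

Step 9
Reactants: 11 2-{[(tert-butyldimethylsilyl)oxy]methyl}-4-methoxy-5-[1-(phenylsulfonyl)-TBDPSO-farnesyl]phenol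
Product: 12 2-{[(tert-butyldimethylsilyl)oxy]methyl}-4-methoxy-5-(TBDPSO-farnesyl)phenol
Conditions: PdCl2(dppp) (5 mol %), LiBHEt3 (3.5 equiv), THF, 0 °C → rt
Reagents that add atoms: none
Why: Palladium-catalysed reductive desulfonylation of an allylic sulfone, in which hydride is delivered to the less substituted (benzylic) terminus of the π-allyl complex so the 2E trisubstituted alkene stays in place.

Step 10
Reactants: 12 2-{[(tert-butyldimethylsilyl)oxy]methyl}-4-methoxy-5-(TBDPSO-farnesyl)phenol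
Product: 13 2-{[(tert-butyldimethylsilyl)oxy]methyl}-4,4-dimethoxy-5-(TBDPSO-farnesyl)cyclohexa-2,5-dien-1-one
Conditions: PhI(OAc)2 (1.1 equiv), NaHCO3, MeOH, 0 °C
Reagents that add atoms: methanol CO
Why: Second oxidative dearomatisation; the carbonyl sits next to the CH2O-bearing carbon and the ketal next to the farnesyl-bearing carbon, which is the oxidation pattern of the target.

Step 11
Reactants: 13 2-{[(tert-butyldimethylsilyl)oxy]methyl}-4,4-dimethoxy-5-(TBDPSO-farnesyl)cyclohexa-2,5-dien-1-one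
Product: 14 2-(hydroxymethyl)-4,4-dimethoxy-5-(TBDPSO-farnesyl)cyclohexa-2,5-dien-1-one
Conditions: CSA (10 mol %), MeOH, 0 °C
Reagents that add atoms: none
Why: Acid-catalysed methanolysis removes the primary TBS ether far faster than the TBDPS ether, and in methanol the dimethyl ketal only undergoes degenerate exchange.

Step 12
Reactants: 14 2-(hydroxymethyl)-4,4-dimethoxy-5-(TBDPSO-farnesyl)cyclohexa-2,5-dien-1-one
Product: 15 [3,3-dimethoxy-6-oxo-4-(TBDPSO-farnesyl)cyclohexa-1,4-dien-1-yl]methyl acetate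
Conditions: Ac2O, pyridine, CH2Cl2, 0 °C → rt (no DMAP)
Reagents that add atoms: acetic anhydride CC(=O)OC(C)=O
Why: Simple O-acylation installs the target acetate early, where it also deactivates its own ring alkene for step 14.

Step 13
Reactants: 15 [3,3-dimethoxy-6-oxo-4-(TBDPSO-farnesyl)cyclohexa-1,4-dien-1-yl]methyl acetate
Product: 16 [(6S)-6-hydroxy-3,3-dimethoxy-4-(TBDPSO-farnesyl)cyclohexa-1,4-dien-1-yl]methyl acetate
Conditions: (R)-2-methyl-CBS-oxazaborolidine (0.3 equiv), catecholborane (1.8 equiv), toluene, –78 → –40 °C; MeOH quench, pH 7 buffer; Et3N-deactivated SiO2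
Reagents that add atoms: none
Why: Corey–Bakshi–Shibata 1,2-reduction in which the α-(acetoxymethyl)-substituted enone arm acts as the large group, so the (R)-catalyst delivers hydride to the face that gives the (S)-carbinol (the C5 R centre of the target), without hydroborating the chain alkenes.

Step 14
Reactants: 16 [(6S)-6-hydroxy-3,3-dimethoxy-4-(TBDPSO-farnesyl)cyclohexa-1,4-dien-1-yl]methyl acetate
Product: 17 [(1R,5R,6R)-5-hydroxy-2,2-dimethoxy-1-(TBDPSO-farnesyl)-7-oxabicyclo[4.1.0]hept-3-en-4-yl]methyl acetate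
Conditions: VO(acac)2 (5 mol %), t-BuOOH (5.5 M in decane, 1.3 equiv), CH2Cl2, 0 °C; Na2S2O3/NaHCO3 work-up
Reagents that add atoms: tert-butyl hydroperoxide CC(C)(C)OO
Why: Hydroxyl-directed vanadium-catalysed epoxidation delivers oxygen syn to the OH onto the electron-richer farnesyl-bearing ring alkene (the acetoxymethyl-bearing alkene is deactivated, the chain alkenes are undirected), setting both epoxide centres cis to the carbinol.

Step 15
Reactants: 17 [(1R,5R,6R)-5-hydroxy-2,2-dimethoxy-1-(TBDPSO-farnesyl)-7-oxabicyclo[4.1.0]hept-3-en-4-yl]methyl acetate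
Product: 18 [(1R,5R,6R)-5-hydroxy-2-oxo-1-(TBDPSO-farnesyl)-7-oxabicyclo[4.1.0]hept-3-en-4-yl]methyl acetate
Conditions: montmorillonite K10, wet CH2Cl2, rt
Reagents that add atoms: water O
Why: Mild solid-acid hydrolysis of the allylic dimethyl ketal unveils the enone carbonyl next to the quaternary epoxide carbon without touching the epoxide, acetate, silyl ether or any stereocentre.

Step 16
Reactants: 18 [(1R,5R,6R)-5-hydroxy-2-oxo-1-(TBDPSO-farnesyl)-7-oxabicyclo[4.1.0]hept-3-en-4-yl]methyl acetate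
Product: 19 {(1R,5R,6R)-5-hydroxy-1-[(2E,6E,10E)-12-hydroxy-3,7,11-trimethyldodeca-2,6,10-trien-1-yl]-2-oxo-7-oxabicyclo[4.1.0]hept-3-en-4-yl}methyl acetate (CNP0336169.1)
Conditions: HF·pyridine, pyridine, THF, 0 °C → rt
Reagents that add atoms: none
Why: Fluoride-mediated Si–O cleavage under non-basic conditions frees the chain alcohol while avoiding 1,3-acetyl migration and epoxy-enone degradation.

**Compound list**
1 | (2E,6E)-farnesol | CC(C)=CCC/C(C)=C/CC/C(C)=C/CO | starting material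
2 | (2E,6E)-farnesyl bromide | CC(C)=CCC/C(C)=C/CC/C(C)=C/CBr | intermediate
3 | (2E,6E)-farnesyl phenyl sulfone | CC(C)=CCC/C(C)=C/CC/C(C)=C/CS(=O)(=O)c1ccccc1 | intermediate
4 | (2E,6E,10E)-2,6,10-trimethyl-12-(phenylsulfonyl)dodeca-2,6,10-trien-1-ol | OC/C(C)=C/CC/C(C)=C/CC/C(C)=C/CS(=O)(=O)c1ccccc1 | intermediate
5 | tert-butyl(diphenyl){[(2E,6E,10E)-2,6,10-trimethyl-12-(phenylsulfonyl)dodeca-2,6,10-trien-1-yl]oxy}silane | CC(C)(C)[Si](c1ccccc1)(c1ccccc1)OC/C(C)=C/CC/C(C)=C/CC/C(C)=C/CS(=O)(=O)c1ccccc1 | intermediate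
6 | 2-hydroxy-5-methoxybenzaldehyde | COc1ccc(O)c(C=O)c1 | starting material
7 | 2-(hydroxymethyl)-4-methoxyphenol | COc1ccc(O)c(CO)c1 | intermediate
8 | 2-{[(tert-butyldimethylsilyl)oxy]methyl}-4-methoxyphenol | COc1ccc(O)c(CO[Si](C)(C)C(C)(C)C)c1 | intermediate
9 | 2-{[(tert-butyldimethylsilyl)oxy]methyl}-4,4-dimethoxycyclohexa-2,5-dien-1-one | COC1(OC)C=CC(=O)C(CO[Si](C)(C)C(C)(C)C)=C1 | intermediate
10 | 2-{[(tert-butyldimethylsilyl)oxy]methyl}-4,4-dimethoxy-5-[(2E,6E,10E)-12-(tert-butyldiphenylsilyloxy)-3,7,11-trimethyl-1-(phenylsulfonyl)dodeca-2,6,10-trien-1-yl]cyclohex-2-en-1-one (diastereomer mixture) | COC1(OC)C=C(CO[Si](C)(C)C(C)(C)C)C(=O)CC1C(/C=C(\C)CC/C=C(\C)CC/C=C(\C)CO[Si](c2ccccc2)(c2ccccc2)C(C)(C)C)S(=O)(=O)c2ccccc2 | intermediate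
11 | 2-{[(tert-butyldimethylsilyl)oxy]methyl}-4-methoxy-5-[(2E,6E,10E)-12-(tert-butyldiphenylsilyloxy)-3,7,11-trimethyl-1-(phenylsulfonyl)dodeca-2,6,10-trien-1-yl]phenol (racemic at the sulfonyl carbon) | COc1cc(CO[Si](C)(C)C(C)(C)C)c(O)cc1C(/C=C(\C)CC/C=C(\C)CC/C=C(\C)CO[Si](c2ccccc2)(c2ccccc2)C(C)(C)C)S(=O)(=O)c2ccccc2 | intermediate
12 | 2-{[(tert-butyldimethylsilyl)oxy]methyl}-4-methoxy-5-[(2E,6E,10E)-12-(tert-butyldiphenylsilyloxy)-3,7,11-trimethyldodeca-2,6,10-trien-1-yl]phenol | COc1cc(CO[Si](C)(C)C(C)(C)C)c(O)cc1C/C=C(\C)CC/C=C(\C)CC/C=C(\C)CO[Si](c2ccccc2)(c2ccccc2)C(C)(C)C | intermediate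
13 | 2-{[(tert-butyldimethylsilyl)oxy]methyl}-4,4-dimethoxy-5-[(2E,6E,10E)-12-(tert-butyldiphenylsilyloxy)-3,7,11-trimethyldodeca-2,6,10-trien-1-yl]cyclohexa-2,5-dien-1-one | COC1(OC)C=C(CO[Si](C)(C)C(C)(C)C)C(=O)C=C1C/C=C(\C)CC/C=C(\C)CC/C=C(\C)CO[Si](c2ccccc2)(c2ccccc2)C(C)(C)C | intermediate
14 | 2-(hydroxymethyl)-4,4-dimethoxy-5-[(2E,6E,10E)-12-(tert-butyldiphenylsilyloxy)-3,7,11-trimethyldodeca-2,6,10-trien-1-yl]cyclohexa-2,5-dien-1-one | COC1(OC)C=C(CO)C(=O)C=C1C/C=C(\C)CC/C=C(\C)CC/C=C(\C)CO[Si](c2ccccc2)(c2ccccc2)C(C)(C)C | intermediate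
15 | {3,3-dimethoxy-6-oxo-4-[(2E,6E,10E)-12-(tert-butyldiphenylsilyloxy)-3,7,11-trimethyldodeca-2,6,10-trien-1-yl]cyclohexa-1,4-dien-1-yl}methyl acetate | COC1(OC)C=C(COC(C)=O)C(=O)C=C1C/C=C(\C)CC/C=C(\C)CC/C=C(\C)CO[Si](c2ccccc2)(c2ccccc2)C(C)(C)C | intermediate
16 | {(6S)-6-hydroxy-3,3-dimethoxy-4-[(2E,6E,10E)-12-(tert-butyldiphenylsilyloxy)-3,7,11-trimethyldodeca-2,6,10-trien-1-yl]cyclohexa-1,4-dien-1-yl}methyl acetate | CC(=O)OCC1=CC(OC)(OC)C(C/C=C(\C)CC/C=C(\C)CC/C=C(\C)CO[Si](c2ccccc2)(c2ccccc2)C(C)(C)C)=C[C@@H]1O | intermediate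
17 | {(1R,5R,6R)-5-hydroxy-2,2-dimethoxy-1-[(2E,6E,10E)-12-(tert-butyldiphenylsilyloxy)-3,7,11-trimethyldodeca-2,6,10-trien-1-yl]-7-oxabicyclo[4.1.0]hept-3-en-4-yl}methyl acetate (epoxide cis to OH) | CC(=O)OCC1=CC(OC)(OC)[C@]2(C/C=C(\C)CC/C=C(\C)CC/C=C(\C)CO[Si](c3ccccc3)(c3ccccc3)C(C)(C)C)O[C@@H]2[C@@H]1O | intermediate
18 | {(1R,5R,6R)-5-hydroxy-2-oxo-1-[(2E,6E,10E)-12-(tert-butyldiphenylsilyloxy)-3,7,11-trimethyldodeca-2,6,10-trien-1-yl]-7-oxabicyclo[4.1.0]hept-3-en-4-yl}methyl acetate | CC(=O)OCC1=CC(=O)[C@]2(C/C=C(\C)CC/C=C(\C)CC/C=C(\C)CO[Si](c3ccccc3)(c3ccccc3)C(C)(C)C)O[C@@H]2[C@@H]1O | intermediate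
19 | {(1R,5R,6R)-5-hydroxy-1-[(2E,6E,10E)-12-hydroxy-3,7,11-trimethyldodeca-2,6,10-trien-1-yl]-2-oxo-7-oxabicyclo[4.1.0]hept-3-en-4-yl}methyl acetate | CC(=O)OCC1=CC(=O)[C@]2(C/C=C(\C)CC/C=C(\C)CC/C=C(\C)CO)O[C@@H]2[C@@H]1O | target

**Step count:** 16 steps in total; longest linear sequence 13 steps (steps 1–4, 8–16, from farnesol).

**Three steps most likely to fail, with fallbacks**

Step 8 (key Michael union). The risks are competing 1,2-addition and attack on the CH2OTBS-bearing enone arm. The fallback sets out from 5 and keeps the Michael union but removes the regiochemical question. Lithiated 5 is added to the symmetrical commercial monoketal 4,4-dimethoxycyclohexa-2,5-dien-1-one F1, giving the adduct 4,4-dimethoxy-5-(sulfonyl-TBDPSO-farnesyl)cyclohex-2-en-1-one F2. CSA aromatises it to the sulfonyl phenol F3, and PdCl2(dppp)/LiBHEt3 gives 4-methoxy-3-(TBDPSO-farnesyl)phenol F4. The one-carbon unit is then introduced by Mg-mediated ortho-formylation (MgCl2, Et3N, paraformaldehyde, THF, reflux) at the unhindered ortho position para to the chain, giving 2-hydroxy-5-methoxy-4-(TBDPSO-farnesyl)benzaldehyde F5. NaBH4 gives 2-(hydroxymethyl)-4-methoxy-5-(TBDPSO-farnesyl)phenol F6, and selective TBS silylation comes back to the route at 12.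

Step 13 (CBS reduction). The risks are insufficient ee, because both carbonyl flanks are vinylic, and the acid lability of the dienol ketal. The fallback sets out from 15. Luche reduction (NaBH4, CeCl3·7H2O, MeOH, –78 °C) gives the racemic dienol rac-[6-hydroxy-3,3-dimethoxy-4-(TBDPSO-farnesyl)cyclohexa-1,4-dien-1-yl]methyl acetate F7. Lipase-catalysed kinetic resolution (Burkholderia cepacia lipase, vinyl butanoate, MTBE, trace Et3N) should acylate the (R)-alcohol (Kazlauskas rule) to the (R)-butanoate F8, leaving the unreacted (S)-alcohol, which is 16, where the route is rejoined.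

Step 14 (directed epoxidation). The risk is that the vanadate also epoxidises the acetoxymethyl-bearing ring alkene or oxidises the bis-allylic alcohol back to 15. The fallback sets out from 16 and makes the competing alkene an electron-poor enal. K2CO3/MeOH (0 °C) gives the diol (6S)-6-hydroxy-1-(hydroxymethyl)-3,3-dimethoxy-4-(TBDPSO-farnesyl)cyclohexa-1,4-diene F9. Cu(I)/bipyridine/TEMPO/N-methylimidazole under air oxidises only the primary allylic alcohol to the hydroxy enal F10. VO(acac)2/t-BuOOH can then epoxidise only the farnesyl-bearing alkene, syn to OH, giving the epoxy enal F11. NaBH4/CeCl3 (–78 °C) gives the epoxy diol F12, and AcCl/2,4,6-collidine (–78 °C, primary-selective) comes back to the route at 17.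

**Further compounds**
F1 | step 8 | 4,4-dimethoxycyclohexa-2,5-dien-1-one | COC1(OC)C=CC(=O)C=C1
F2 | step 8 | 4,4-dimethoxy-5-[(2E,6E,10E)-12-(tert-butyldiphenylsilyloxy)-3,7,11-trimethyl-1-(phenylsulfonyl)dodeca-2,6,10-trien-1-yl]cyclohex-2-en-1-one | COC1(OC)C=CC(=O)CC1C(/C=C(\C)CC/C=C(\C)CC/C=C(\C)CO[Si](c2ccccc2)(c2ccccc2)C(C)(C)C)S(=O)(=O)c2ccccc2
F3 | step 8 | 4-methoxy-3-[(2E,6E,10E)-12-(tert-butyldiphenylsilyloxy)-3,7,11-trimethyl-1-(phenylsulfonyl)dodeca-2,6,10-trien-1-yl]phenol | COc1ccc(O)cc1C(/C=C(\C)CC/C=C(\C)CC/C=C(\C)CO[Si](c2ccccc2)(c2ccccc2)C(C)(C)C)S(=O)(=O)c2ccccc2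
F4 | step 8 | 4-methoxy-3-[(2E,6E,10E)-12-(tert-butyldiphenylsilyloxy)-3,7,11-trimethyldodeca-2,6,10-trien-1-yl]phenol | COc1ccc(O)cc1C/C=C(\C)CC/C=C(\C)CC/C=C(\C)CO[Si](c2ccccc2)(c2ccccc2)C(C)(C)C
F5 | step 8 | 2-hydroxy-5-methoxy-4-[(2E,6E,10E)-12-(tert-butyldiphenylsilyloxy)-3,7,11-trimethyldodeca-2,6,10-trien-1-yl]benzaldehyde | COc1cc(C=O)c(O)cc1C/C=C(\C)CC/C=C(\C)CC/C=C(\C)CO[Si](c2ccccc2)(c2ccccc2)C(C)(C)C
F6 | step 8 | 2-(hydroxymethyl)-4-methoxy-5-[(2E,6E,10E)-12-(tert-butyldiphenylsilyloxy)-3,7,11-trimethyldodeca-2,6,10-trien-1-yl]phenol | COc1cc(CO)c(O)cc1C/C=C(\C)CC/C=C(\C)CC/C=C(\C)CO[Si](c2ccccc2)(c2ccccc2)C(C)(C)C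
F7 | step 13 | rac-{6-hydroxy-3,3-dimethoxy-4-[(2E,6E,10E)-12-(tert-butyldiphenylsilyloxy)-3,7,11-trimethyldodeca-2,6,10-trien-1-yl]cyclohexa-1,4-dien-1-yl}methyl acetate | CC(=O)OCC1=CC(OC)(OC)C(C/C=C(\C)CC/C=C(\C)CC/C=C(\C)CO[Si](c2ccccc2)(c2ccccc2)C(C)(C)C)=CC1O
F8 | step 13 | (1R)-2-(acetoxymethyl)-4,4-dimethoxy-5-[(2E,6E,10E)-12-(tert-butyldiphenylsilyloxy)-3,7,11-trimethyldodeca-2,6,10-trien-1-yl]cyclohexa-2,5-dien-1-yl butanoate | CC(=O)OCC1=CC(OC)(OC)C(C/C=C(\C)CC/C=C(\C)CC/C=C(\C)CO[Si](c2ccccc2)(c2ccccc2)C(C)(C)C)=C[C@H]1OC(=O)CCC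
F9 | step 14 | (6S)-6-hydroxy-1-(hydroxymethyl)-3,3-dimethoxy-4-[(2E,6E,10E)-12-(tert-butyldiphenylsilyloxy)-3,7,11-trimethyldodeca-2,6,10-trien-1-yl]cyclohexa-1,4-diene | OCC1=CC(OC)(OC)C(C/C=C(\C)CC/C=C(\C)CC/C=C(\C)CO[Si](c2ccccc2)(c2ccccc2)C(C)(C)C)=C[C@@H]1O
F10 | step 14 | 6-hydroxy-3,3-dimethoxy-4-[(2E,6E,10E)-12-(tert-butyldiphenylsilyloxy)-3,7,11-trimethyldodeca-2,6,10-trien-1-yl]cyclohexa-1,4-diene-1-carbaldehyde (carbinol configured as in 16) | O=CC1=CC(OC)(OC)C(C/C=C(\C)CC/C=C(\C)CC/C=C(\C)CO[Si](c2ccccc2)(c2ccccc2)C(C)(C)C)=C[C@@H]1O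
F11 | step 14 | 5-hydroxy-2,2-dimethoxy-1-[(2E,6E,10E)-12-(tert-butyldiphenylsilyloxy)-3,7,11-trimethyldodeca-2,6,10-trien-1-yl]-7-oxabicyclo[4.1.0]hept-3-ene-4-carbaldehyde (ring stereocentres as in 17) | O=CC1=CC(OC)(OC)[C@]2(C/C=C(\C)CC/C=C(\C)CC/C=C(\C)CO[Si](c3ccccc3)(c3ccccc3)C(C)(C)C)O[C@@H]2[C@@H]1O
F12 | step 14 | 4-(hydroxymethyl)-2,2-dimethoxy-1-[(2E,6E,10E)-12-(tert-butyldiphenylsilyloxy)-3,7,11-trimethyldodeca-2,6,10-trien-1-yl]-7-oxabicyclo[4.1.0]hept-3-en-5-ol (ring stereocentres as in 17) | OCC1=CC(OC)(OC)[C@]2(C/C=C(\C)CC/C=C(\C)CC/C=C(\C)CO[Si](c3ccccc3)(c3ccccc3)C(C)(C)C)O[C@@H]2[C@@H]1O
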